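Late in a run a flask holds no more L than its smaller charge pays for, if each L costs one Z. Z stands at 0.0250 M, less than the 0.050 M of D, so Z is the limiting reagent and my ceiling is 50.0% of the D charged. Suppose Z is spent in proportion to what is left of it and to the E charged. It then decays as a first-order lag (pseudo-first-order), and L climbs to the ceiling along the same exponential.

the same everywhere: D 0.050 M
- north-west: Z 0.025 M; E 18 µM; temperature −25 °C; run made earlier
- south: Z 0.025 M; E 85 µM; temperature −14 °C; run made earlier
- south-east: Z 0.025 M; E 330 µM; temperature −25 °C; run made earlier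
- summer: Z 0.0250 M; E 300 µM; temperature −20 °C; time 2.5 h
- dawn: Z 0.0250 M; E 150 µM; temperature −20 °C; time 2.5 h
- noon: Z 0.0250 M; E 20 µM; temperature −20 °C; time 2.5 h
- spring: Z 0.0250 M; E 80 µM; temperature −20 °C; time 2.5 h

| run | time / min | L / % | D / % |
|---|---|---|---|
| north-west | 6.00 | 0 | 99.7 |
| north-west | 12.0 | 0.2 | 99.7 |
| north-west | 20.0 | 0.9 | 100.0 |
| north-west | 40.0 | 0.6 | 99.2 |
| north-west | 80.0 | 1.1 | 99.3 |
| south | 6.00 | 0 | 98.9 |
| south | 12.0 | 1.4 | 97.7 |
| south | 20.0 | 1.3 | 97.8 |
| south | 40.0 | 4.1 | 95.2 |
| south | 80.0 | 7.0 | 90.2 |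
| south-east | 15.0 | 3.2 | 97.1 |
| south-east | 30.0 | 7.1 | 92.8 |
| south-east | 50.0 | 10.5 | 86.9 |
| south-east | 60.0 | 13.1 | 85.7 |
| south-east | 80.0 | 16.8 | 80.5 |

(scatter of a reading: 0.5 percentage points)

- what was read earlier has a scatter of 0.5 percentage points, one standard deviation
- a reading or a percentage of L counts all its forms, free or not

* the flasks put in order of amount of L, in percent of the D charged, best first, at 2.5 h (summer / dawn / noon / spring)
* the amount of L, in percent of the D charged of the flask you put first, at 2.5 h
* the amount of L, in percent of the D charged of the flask you put last, at 2.5 h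

Turn E first: by hand, L over a fixed time at a fixed temperature rises with E. At −25 °C, going from the north-west run to the south-east run multiplies E by 18.3, and L at 80.0 min goes from 1.1% to 16.8%.

Turn time next: by hand, my lag makes the curve bend. The last south-east reading gives a constant of 931 M⁻¹ h⁻¹. With it the lag puts L at 7.12% at 30.0 min, and the reading there is 7.1%. A straight line through that reading reaches 18.9% at 80.0 min, more than the 16.8% read.

Turn temperature last: by hand, warming speeds the flask. The south run at −14 °C gives 1330 M⁻¹ h⁻¹, and interpolating on a log scale to −20 °C gives 1090 M⁻¹ h⁻¹ for the spending constant, the fraction of Z lost per unit time and per unit of E.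

The time constant is one over this constant times E. For summer it is 3.04 h, so my lag puts L at 28.0%. For noon it is 45.7 h, so my lag puts L at 2.66%.

The forecast gave summer > dawn > spring > noon, with 29% and 2.7%, a little above my top figure, on the ground that the “rate scales about linearly with E”.

The flasks give summer > dawn > spring > noon, with 26.5% and 2.53%.

    Q → E + L (k = 329 h⁻¹, Ea = 57.0 kJ mol⁻¹)
    Z + L ⇌ X, settled at all times (K = 13.0 M⁻¹, ΔH = −74.0 kJ mol⁻¹)
    D + E → J (k = 1620 M⁻¹ h⁻¹, Ea = 41.0 kJ mol⁻¹)
    Z + J ⇌ Q (K = 9.40 M⁻¹, k = 11800 M⁻¹ h⁻¹, Ea = 44.0 kJ mol⁻¹, ΔH = −55.0 kJ mol⁻¹)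
    D + L → G (k = 4.22 M⁻¹ h⁻¹, Ea = 47.0 kJ mol⁻¹)
    (constants at −20 °C)

In noon, the step from Z and J to Q, forward alone, gives Z a half-life of 5.6 h at 2.50 h, and at 1.23 h Q falls back 3.8 times as fast as it goes on to E and L. Multiplying that half-life by one plus this ratio, two values from different moments, gives 26.9 h for Z in noon, and the spending constant gives Z in noon a half-life of 31.7 h. For a flask like noon but with 8.0 × 10⁻⁵ M of E, the spending constant gives 9.83% of L, and that flask stands at 9.35%.

All runs were generated by integration on assumed constants; noise was put on by code.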